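**Strategy.** Numbering: C1 is the lactone carbonyl, C2=C3 the Z-alkene, C5 and C8 the carbinols, C6/C7 the oxirane carbons, C21 the lactone O-bearing methine. The route rests on the C4–C5 bond: the C5 hydroxyl sits δ to C1 across the (2Z)-alkene, a vinylogous aldol retron inside the 22-membered ring. A monovalent-copper dienolate of an open-chain C21 but-3-enoate attacks, through C4, the aldehyde C5 of a trans-6,7-epoxy aldehyde (C8 as TES ether). This single macrocyclisation closes the lactone ring and sets C5 and the Z-olefin. The chain comes from 1-bromo-10-chlorodecane, (S)-epichlorohydrin and (R)-propylene oxide.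

Key step: step 8

Assumption: 1-bromo-10-chlorodecane is treated as a catalogue chemical (otherwise it is one bromination step from commercial 10-chlorodecan-1-ol).

Step 1
Reactants: 1 1-bromo-10-chlorodecane; 2 (S)-epichlorohydrin
Product: 4 (2S)-1,13-dichlorotridecan-2-ol, via 10-chlorodecylmagnesium bromide 3 (not isolated)
Conditions: Mg, THF, 25 °C; then 2, CuI (10 mol%), −40 → −20 °C; aq NH4Cl
Reagents that add atoms: none
Why: Magnesium inserts selectively into the C–Br bond, and the CuI-catalysed Grignard opening of the oxirane at its unsubstituted carbon (SN2) leaves the epichlorohydrin stereocentre untouched, so that it becomes C8 (S).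

Step 2
Reactants: 4 (2S)-1,13-dichlorotridecan-2-ol
Product: 6 (3S)-14-chlorotetradec-1-en-3-ol, via (2S)-2-(11-chloroundecyl)oxirane 5 (not isolated)
Conditions: Me3S+ I− (4 equiv), n-BuLi (3.9 equiv), THF, −10 °C → rt
Reagents that add atoms: trimethylsulfonium iodide, C[S+](C)C.[I-]
Why: Excess dimethylsulfonium methylide closes the chlorohydrin to the terminal epoxide, opens it at CH2 and eliminates Me2S from the resulting alkoxy sulfonium salt (one-carbon epoxide-to-allylic-alcohol homologation); C8 is never touched and the remote primary chloride should be too slow to compete.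

Step 3
Reactants: 6 (3S)-14-chlorotetradec-1-en-3-ol
Product: 7 {[(3S)-14-chlorotetradec-1-en-3-yl]oxy}triethylsilane
Conditions: TESCl, imidazole, DMAP (cat.), CH2Cl2, 0 °C
Reagents that add atoms: chlorotriethylsilane, CC[Si](Cl)(CC)CC
Why: Standard silylation of a secondary alcohol; the TES ether masks O8 through the Grignard, metathesis, epoxidation and aldol steps and makes the later C21 hydroxyl the only free one.

Step 4
Reactants: 7 {[(3S)-14-chlorotetradec-1-en-3-yl]oxy}triethylsilane; 8 (R)-propylene oxide
Product: 10 (2R,15S)-15-(triethylsilyloxy)heptadec-16-en-2-ol, via [(12S)-12-(triethylsilyloxy)tetradec-13-en-1-yl]magnesium chloride 9 (not isolated)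
Conditions: Mg (activated with 1,2-dibromoethane), THF, reflux; then CuI (10 mol%), 8, −30 → 0 °C; aq NH4Cl
Reagents that add atoms: none
Why: Grignard formation from the primary chloride tolerates the allylic silyl ether, and CuI-catalysed opening of (R)-propylene oxide at CH2 gives the (R)-methylcarbinol C21 with the epoxide stereocentre unchanged.

Step 5
Reactants: 10 (2R,15S)-15-(triethylsilyloxy)heptadec-16-en-2-ol; 11 (E)-but-2-enal (crotonaldehyde)
Product: 12 (2E,4S,17R)-17-hydroxy-4-(triethylsilyloxy)octadec-2-enal
Conditions: second-generation Hoveyda–Grubbs catalyst (5 mol%), 11 (5 equiv), CH2Cl2, 40 °C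
Reagents that add atoms: none
Why: Olefin cross-metathesis of the hindered allylic silyl ether with the electron-poor partner crotonaldehyde should favour the cross product and give the (E)-enal under thermodynamic control, the free C21 hydroxyl being tolerated.

Step 6
Reactants: 12 (2E,4S,17R)-17-hydroxy-4-(triethylsilyloxy)octadec-2-enal; 13 but-3-enoic acid
Product: 14 (2R,15S,16E)-18-oxo-15-(triethylsilyloxy)octadec-16-en-2-yl but-3-enoate
Conditions: DCC, DMAP (5 mol%), CH2Cl2, 0 °C
Reagents that add atoms: none
Why: Steglich esterification at 0 °C with only catalytic DMAP acylates the sole free hydroxyl while keeping the but-3-enoate out of conjugation; C21 keeps its configuration because its C–O bond is not broken.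

Step 7
Reactants: 14 (2R,15S,16E)-18-oxo-15-(triethylsilyloxy)octadec-16-en-2-yl but-3-enoate
Product: 15 (2R,15S)-15-[(2S,3S)-3-formyloxiran-2-yl]-15-(triethylsilyloxy)pentadecan-2-yl but-3-enoate
Conditions: (S)-2-{bis[3,5-bis(trifluoromethyl)phenyl](trimethylsilyloxy)methyl}pyrrolidine (10 mol%), 35% aq H2O2 (1.3 equiv), CH2Cl2, rt
Reagents that add atoms: hydrogen peroxide, OO
Why: Iminium-catalysed nucleophilic epoxidation with a Jørgensen–Hayashi catalyst: hydroperoxide should add to C7 on the face of the s-trans E-iminium ion opposite the shielding diaryl(silyloxy)methyl arm and the enamine then closes the trans-oxirane, so the catalyst sets C6 and C7 (spatially as in the target), while the unconjugated but-3-enoate is inert to H2O2.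

Step 8
Reactants: 15 (2R,15S)-15-[(2S,3S)-3-formyloxiran-2-yl]-15-(triethylsilyloxy)pentadecan-2-yl but-3-enoate
Product: 16 8-O-triethylsilyl CIML C, (2Z,5S,6R,7S,8S,21R)-6,7-epoxy-5-hydroxy-8-(triethylsilyloxy)docos-2-en-21-olide
Conditions: [Cu(CH3CN)4]PF6 (10 mol%), DTBM-SEGPHOS (11 mol%, antipode chosen for the 5S alcohol), Et3N (20 mol%), THF, 0 °C, 15 added by syringe pump over 12 h (final 1 mM); AcOH quench at 0 °C
Reagents that add atoms: none
Why: Proposed new method: the monovalent-copper/bisphosphine complex and Et3N deprotonate C2 of the but-3-enoate (soft Lewis acid/Brønsted base activation) to a copper dienolate that adds through its γ-carbon C4 to the aldehyde C5 in a six-membered chair-like transition state (Cu–C2–C3=C4···C5=O) with the ester group pseudoaxial, which makes the new C2=C3 bond Z, and proton transfer then frees the C5 alcohol and the catalyst. The closest known reaction type is the intermolecular direct vinylogous aldol reaction of β,γ-unsaturated esters with aldehydes under this kind of catalyst (γ- and Z-selective), and ring closure by a vinylogous aldol is known from the aluminium tris(2,6-diphenylphenoxide)-mediated macrolactonisation, which however gives E-enoates. The 22-membered lactone closes in a 22-exo-trig mode at C5. The new stereocentre C5 (S) is controlled by the ligand, which has to deliver C4 to the Si face of the aldehyde against the modest intrinsic anti preference of a trans-epoxy aldehyde; the ligand antipode is to be selected on that basis and its sense should be confirmed on a simple trans-epoxy aldehyde. The step needs γ- over α-attack (bulky ligand, closed transition state), cyclisation over oligomerisation (slow addition to about 1 mM) and aldol over lactonisation of the Z-aldolate onto C1 (slowed by the α-branched C21 ester oxygen and fast protonation). In the substrate the aldehyde carries no enolisable α-hydrogen, so only the ester can be deprotonated, and the oxirane, TES ether and ester should be inert to the mild amine base.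

Step 9
Reactants: 16 8-O-triethylsilyl CIML C
Product: 17 CIML C
Conditions: HF·pyridine, pyridine, THF, 0 °C
Reagents that add atoms: none
Why: Buffered HF·pyridine should cleave the secondary TES ether at 0 °C without touching the oxirane, the Z-enoate or the lactone, and it avoids the alkoxide that could trigger translactonisation to the six-membered lactone.

**Compound list**

1 | 1-bromo-10-chlorodecane | ClCCCCCCCCCCBr | starting material
2 | (S)-epichlorohydrin, (2S)-2-(chloromethyl)oxirane | ClC[C@@H]1CO1 | starting material
3 | 10-chlorodecylmagnesium bromide | ClCCCCCCCCCC[Mg]Br | intermediate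
4 | (2S)-1,13-dichlorotridecan-2-ol | ClCCCCCCCCCCC[C@H](O)CCl | intermediate
5 | (2S)-2-(11-chloroundecyl)oxirane | ClCCCCCCCCCCC[C@H]1CO1 | intermediate
6 | (3S)-14-chlorotetradec-1-en-3-ol | ClCCCCCCCCCCC[C@H](O)C=C | intermediate
7 | {[(3S)-14-chlorotetradec-1-en-3-yl]oxy}triethylsilane | ClCCCCCCCCCCC[C@H](O[Si](CC)(CC)CC)C=C | intermediate
8 | (R)-propylene oxide, (2R)-2-methyloxirane | C[C@@H]1CO1 | starting material
9 | [(12S)-12-(triethylsilyloxy)tetradec-13-en-1-yl]magnesium chloride | Cl[Mg]CCCCCCCCCCC[C@H](O[Si](CC)(CC)CC)C=C | intermediate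
10 | (2R,15S)-15-(triethylsilyloxy)heptadec-16-en-2-ol | C[C@@H](O)CCCCCCCCCCCC[C@H](O[Si](CC)(CC)CC)C=C | intermediate
11 | (E)-but-2-enal (crotonaldehyde) | C/C=C/C=O | starting material
12 | (2E,4S,17R)-17-hydroxy-4-(triethylsilyloxy)octadec-2-enal | C[C@@H](O)CCCCCCCCCCCC[C@H](O[Si](CC)(CC)CC)/C=C/C=O | intermediate
13 | but-3-enoic acid | C=CCC(=O)O | starting material
14 | (2R,15S,16E)-18-oxo-15-(triethylsilyloxy)octadec-16-en-2-yl but-3-enoate | C=CCC(=O)O[C@H](C)CCCCCCCCCCCC[C@H](O[Si](CC)(CC)CC)/C=C/C=O | intermediate
15 | (2R,15S)-15-[(2S,3S)-3-formyloxiran-2-yl]-15-(triethylsilyloxy)pentadecan-2-yl but-3-enoate (oxirane carbons spatially as C6/C7 of the target) | C=CCC(=O)O[C@H](C)CCCCCCCCCCCC[C@H](O[Si](CC)(CC)CC)[C@H]1O[C@@H]1C=O | intermediate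
16 | 8-O-triethylsilyl CIML C, (2Z,5S,6R,7S,8S,21R)-6,7-epoxy-5-hydroxy-8-(triethylsilyloxy)docos-2-en-21-olide (C7 spatially as in the target; its descriptor changes with the silyl group) | C[C@@H]1CCCCCCCCCCCC[C@H](O[Si](CC)(CC)CC)[C@H]2O[C@@H]2[C@@H](O)C/C=C\C(=O)O1 | intermediate
17 | CIML C, (2Z,5S,6R,7R,8S,21R)-6,7-epoxy-5,8-dihydroxydocos-2-en-21-olide | C[C@@H]1CCCCCCCCCCCC[C@H](O)[C@H]2O[C@@H]2[C@@H](O)C/C=C\C(=O)O1 | target

**Step count.** Total: 9 steps. Longest linear sequence: 9 steps (from 1).

**Steps most likely to fail**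

1. Step 8 (proposed new method). The ring closure may lose out to oligomerisation, to migration of the but-3-enoate double bond into conjugation, or to attack of the Z-aldolate on C1 with opening of the macrocycle to a six-membered lactone. The ligand may also fail to override the substrate's facial bias at C5. The fallback uses known chemistry, sets out from 12 and comes back at 17. Compound 12 is acylated with acryloyl chloride and iPr2NEt (CH2Cl2, −20 °C) to the acrylate ester F1. This is epoxidised under the step 7 conditions to the epoxy aldehyde F2. The C4–C5 bond is then made intermolecularly by Brown allylboration with B-allyldiisopinocampheylborane derived from (+)-α-pinene (Et2O, −78 °C, NaBO3 work-up), which should attack the Si face under reagent control and give the homoallylic alcohol F3. Silylation (TESOTf, 2,6-lutidine) gives the bis-TES diene F4. The ring is closed at C2=C3 by Z-selective ring-closing metathesis with a molybdenum monoaryloxide pyrrolide alkylidene catalyst (benzene, 1 mM, reduced pressure), giving the bis-TES macrolactone F5. HF·pyridine/pyridine then removes both silyl groups to give 17.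

2. Step 7. Catalyst and substrate control may be mismatched at C7 next to the silyloxy-bearing C8, and the epoxy aldehyde may degrade under the aqueous amine conditions. The fallback sets out from 14 and comes back at 15. Luche reduction (NaBH4, CeCl3·7H2O, MeOH, −40 °C) gives the allylic alcohol F6. Sharpless asymmetric epoxidation (Ti(OiPr)4, D-(−)-diisopropyl tartrate, t-BuOOH, 4 Å molecular sieves, CH2Cl2, −20 °C) sets C6/C7 under reagent control and gives the epoxy alcohol F7. Dess–Martin periodinane with NaHCO3 then oxidises it to 15.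

3. Step 6. During acyl activation the double bond of the but-3-enoyl group may migrate into conjugation (through a vinylketene or a dienolate), giving the crotonate. The fallback forms the ester by carboxylate alkylation with inversion instead of acyl transfer; it sets out from 7 and comes back at 14. The Grignard reagent 9 is made as in step 4 but opens (S)-propylene oxide (C[C@H]1CO1), giving the C21-epimeric alcohol F8. Cross-metathesis with 11 as in step 5 gives the epimeric hydroxy enal F9. Mitsunobu esterification with 13 (PPh3, DIAD, THF, 0 °C) inverts C21 and gives 14.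

Further compounds
F1 | step 8 | (2R,15S,16E)-18-oxo-15-(triethylsilyloxy)octadec-16-en-2-yl prop-2-enoate | C=CC(=O)O[C@H](C)CCCCCCCCCCCC[C@H](O[Si](CC)(CC)CC)/C=C/C=O
F2 | step 8 | (2R,15S)-15-[(2S,3S)-3-formyloxiran-2-yl]-15-(triethylsilyloxy)pentadecan-2-yl prop-2-enoate | C=CC(=O)O[C@H](C)CCCCCCCCCCCC[C@H](O[Si](CC)(CC)CC)[C@H]1O[C@@H]1C=O
F3 | step 8 | (2R,15S)-15-{(2S,3R)-3-[(1S)-1-hydroxybut-3-en-1-yl]oxiran-2-yl}-15-(triethylsilyloxy)pentadecan-2-yl prop-2-enoate | C=CC(=O)O[C@H](C)CCCCCCCCCCCC[C@H](O[Si](CC)(CC)CC)[C@H]1O[C@@H]1[C@@H](O)CC=C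
F4 | step 8 | (2R,15S)-15-{(2S,3S)-3-[(1S)-1-(triethylsilyloxy)but-3-en-1-yl]oxiran-2-yl}-15-(triethylsilyloxy)pentadecan-2-yl prop-2-enoate | C=CC(=O)O[C@H](C)CCCCCCCCCCCC[C@H](O[Si](CC)(CC)CC)[C@H]1O[C@@H]1[C@@H](O[Si](CC)(CC)CC)CC=C
F5 | step 8 | 5,8-bis-O-triethylsilyl CIML C | C[C@@H]1CCCCCCCCCCCC[C@H](O[Si](CC)(CC)CC)[C@H]2O[C@@H]2[C@@H](O[Si](CC)(CC)CC)C/C=C\C(=O)O1
F6 | step 7 | (2R,15S,16E)-18-hydroxy-15-(triethylsilyloxy)octadec-16-en-2-yl but-3-enoate | C=CCC(=O)O[C@H](C)CCCCCCCCCCCC[C@H](O[Si](CC)(CC)CC)/C=C/CO
F7 | step 7 | (2R,15S)-15-[(2S,3R)-3-(hydroxymethyl)oxiran-2-yl]-15-(triethylsilyloxy)pentadecan-2-yl but-3-enoate | C=CCC(=O)O[C@H](C)CCCCCCCCCCCC[C@H](O[Si](CC)(CC)CC)[C@H]1O[C@@H]1CO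
F8 | step 6 | (2S,15S)-15-(triethylsilyloxy)heptadec-16-en-2-ol | C[C@H](O)CCCCCCCCCCCC[C@H](O[Si](CC)(CC)CC)C=C
F9 | step 6 | (2E,4S,17S)-17-hydroxy-4-(triethylsilyloxy)octadec-2-enal | C[C@H](O)CCCCCCCCCCCC[C@H](O[Si](CC)(CC)CC)/C=C/C=O
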